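**Retrosynthetic overview**
- Ring A (the δ‑lactone) is closed last by lactonisation of an open hydroxy ester, after the C9a ester centre has been equilibrated.
- The (E)‑alkylidene diene comes from a crossed aldol condensation of a C3 aldehyde (masked as a lactol) with (E)‑4‑hydroxy‑4‑methylpent‑2‑enal, followed by 1,2‑reduction.
- Key step: a keto glutarate with two identical CH2CO2Me arms undergoes a desymmetrising aldol–lactonisation that closes ring B (C9–C9a) and a temporary bridging δ‑lactone (C9–O–C3) in one operation.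
- The keto glutarate comes from a ring C enoate by malonate Michael addition and decarboxylation; ring C comes from an epoxide‑initiated cyclisation of an enol silane, which sets C7 and C12.
- The epoxide comes from geranylacetone and methyl acrylate by cross‑metathesis and Shi epoxidation. Ring order: C, then B plus the bridged lactone, then A.

Assumption: atom labels in the text are those of the target (C1(=O)–O2–C3–C4–C4a, cycloheptane C5–C9 and C9a, bridge C10–C11–C12 from C9 to C7; ring A lactone, ring B cycloheptane, ring C cyclohexane), and the L‑fructose‑derived enantiomer of the Shi ketone is taken as purchasable.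

**Step 1**
Reactants: 1 geranylacetone; 2 methyl acrylate
Product: 3 keto dienoate
Conditions: second‑generation Hoveyda–Grubbs catalyst (3 mol %), 2 (5 equiv), CH2Cl2, 40 °C
Reagents that add atoms: none
Why: Olefin cross‑metathesis at the more accessible isopropylidene terminus (the internal trisubstituted alkene is left) installs an (E)‑enoate, which also makes that end inert to the epoxidation that follows.

**Step 2**
Reactants: 3 keto dienoate
Product: 4 (2S,3S)‑epoxy keto enoate
Conditions: L‑fructose‑derived Shi ketone (0.3 equiv), KHSO5, K2CO3, Bu4NHSO4, MeCN/dimethoxymethane/aqueous buffer (pH 10.5), 0 °C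
Reagents that add atoms: KHSO5 (potassium peroxymonosulfate), [K+].[O-]S(=O)(=O)OO
Why: Shi asymmetric epoxidation oxidises only the electron‑rich trisubstituted alkene (the enoate does not react with the dioxirane) and the enantiomeric ketone gives the (2S,3S)‑oxirane through the spiro transition state, fixing the future C7 and C12.

**Step 3**
Reactants: 4 (2S,3S)‑epoxy keto enoate
Product: 6 ring C hydroxy ketone enoate, via silyl enol ether 5 (not isolated)
Conditions: LiN(i‑Pr)2, Me3SiCl, THF, −78 °C; then MeAlCl2, CH2Cl2, −90 °C; aq. HCl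
Reagents that add atoms: Me3SiCl (chlorotrimethylsilane), C[Si](C)(C)Cl
Why: Kinetic enolisation of the methyl ketone gives the terminal enol silane, whose carbon opens the activated epoxide at its tertiary carbon with inversion in a 6‑endo epoxide‑initiated (polyene‑type) cyclisation, so ring C forms with the hydroxyl trans to the side chain and cis to the methyl group (C7 S, C12 S).

**Step 4**
Reactants: 6 ring C hydroxy ketone enoate; 7 dimethyl malonate
Product: 9 keto glutarate, via Michael adduct 8 (not isolated)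
Conditions: DBU (0.2 equiv), DMSO, 40 °C; then AcOH (0.2 equiv), LiCl, H2O, 150 °C
Reagents that add atoms: none
Why: Michael addition of malonate to the enoate followed by Krapcho dealkoxycarbonylation gives a 3‑substituted glutarate whose two CH2CO2Me arms are identical, so C4a is not yet a stereocentre.

**Step 5**
Reactants: 9 keto glutarate
Product: 11 tricyclic bridged lactone ester, via aldol adduct 10 (not isolated)
Conditions: KOt‑Bu (0.3 equiv), toluene, 5 Å molecular sieves, 60 °C
Reagents that add atoms: none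
Why: Proposed new method: reversible ester‑enolate aldol addition of either diastereotopic arm to the ring ketone closes ring B on the only face the tether can reach (C9 R), and only the adduct whose second arm is cis to the new bridgehead alkoxide can lactonise with loss of methanol (taken up by the sieves), so the equilibrium drains into one tricycle with C4a fixed as in the target and the C9a ester in its less hindered orientation (9aS, inverted in step 9); the closest known reaction types are tandem intramolecular aldol–lactonisations of keto acids and thermodynamically controlled desymmetrising aldol cyclisations.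

**Step 6**
Reactants: 11 tricyclic bridged lactone ester
Product: 12 bridged lactol ester
Conditions: i‑Bu2AlH (2.2 equiv), CH2Cl2, −78 °C
Reagents that add atoms: none
Why: Low‑temperature partial reduction with i‑Bu2AlH stops at the lactol and should prefer the strained bridged δ‑lactone over the α‑branched methyl ester, unmasking C3 at the aldehyde oxidation level.

**Step 7**
Reactants: 13 2‑methylbut‑3‑en‑2‑ol; 14 crotonaldehyde
Product: 15 (E)‑4‑hydroxy‑4‑methylpent‑2‑enal
Conditions: second‑generation Hoveyda–Grubbs catalyst (3 mol %), CH2Cl2, 40 °C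
Reagents that add atoms: none
Why: Cross‑metathesis of the tertiary allylic alcohol with the enal gives the (E)‑hydroxy enal, a non‑enolisable partner for the condensation.

**Step 8**
Reactants: 12 bridged lactol ester; 15 (E)‑4‑hydroxy‑4‑methylpent‑2‑enal
Product: 16 dienal hydroxy ester
Conditions: pyrrolidine (0.3 equiv), PhCO2H (0.3 equiv), toluene, 40 °C
Reagents that add atoms: none
Why: The lactol opens to the hydroxy aldehyde, whose enamine adds to the enal carbonyl and eliminates (amine‑catalysed crossed aldol condensation), giving the (E)‑2‑alkyl‑2,4‑dienal in which the dienyl chain is anti to the formyl group and therefore cis to C4a, as in the target.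

**Step 9**
Reactants: 16 dienal hydroxy ester
Product: 18 (9aR)‑hydroxy ester, via 9a‑epimeric hydroxy ester 17 (not isolated)
Conditions: NaBH4, CeCl3·7H2O, MeOH, −40 °C; then NaOMe (0.2 equiv), MeOH, 40 °C
Reagents that add atoms: none
Why: Luche reduction gives the primary allylic alcohol without touching the ester, and methoxide then equilibrates the only epimerisable centre C9a through the ester enolate towards the epimer with the ester equatorial on the chair of ring B and trans to the C4a side chain (9aR), under thermodynamic control in methanol where the ester stays open.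

**Step 10**
Reactants: 18 (9aR)‑hydroxy ester
Product: 19 CNP0116574.1
Conditions: 2‑hydroxypyridine (0.2 equiv), toluene, 100 °C
Reagents that add atoms: none
Why: Neutral 2‑hydroxypyridine‑catalysed lactonisation (bifunctional acyl transfer) closes ring A onto the primary allylic alcohol without disturbing the tertiary alcohols or C9a, giving the trans‑fused lactone.

**Compound list**
1 | geranylacetone, (5E)‑6,10‑dimethylundeca‑5,9‑dien‑2‑one | CC(=O)CC/C=C(\C)CCC=C(C)C | starting material
2 | methyl acrylate | C=CC(=O)OC | starting material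
3 | methyl (2E,6E)‑6‑methyl‑10‑oxoundeca‑2,6‑dienoate | COC(=O)/C=C/CC/C(C)=C/CCC(C)=O | intermediate
4 | methyl (2E)‑5‑[(2S,3S)‑2‑methyl‑3‑(3‑oxobutyl)oxiran‑2‑yl]pent‑2‑enoate | COC(=O)/C=C/CC[C@]1(C)O[C@H]1CCC(C)=O | intermediate
5 | methyl (2E)‑5‑[(2S,3S)‑2‑methyl‑3‑[3‑(trimethylsilyloxy)but‑3‑enyl]oxiran‑2‑yl]pent‑2‑enoate | COC(=O)/C=C/CC[C@]1(C)O[C@H]1CCC(=C)O[Si](C)(C)C | intermediate
6 | methyl (2E)‑5‑[(1S,2S)‑2‑hydroxy‑1‑methyl‑5‑oxocyclohexyl]pent‑2‑enoate | COC(=O)/C=C/CC[C@@]1(C)CC(=O)CC[C@@H]1O | intermediate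
7 | dimethyl malonate | COC(=O)CC(=O)OC | starting material
8 | trimethyl 2‑[2‑[(1S,2S)‑2‑hydroxy‑1‑methyl‑5‑oxocyclohexyl]ethyl]propane‑1,1,3‑tricarboxylate (both C2 epimers) | COC(=O)CC(CC[C@@]1(C)CC(=O)CC[C@@H]1O)C(C(=O)OC)C(=O)OC | intermediate
9 | dimethyl 3‑[2‑[(1S,2S)‑2‑hydroxy‑1‑methyl‑5‑oxocyclohexyl]ethyl]pentanedioate | COC(=O)CC(CC(=O)OC)CC[C@@]1(C)CC(=O)CC[C@@H]1O | intermediate
10 | methyl (1R,2S,3R,6S,7S)‑1,7‑dihydroxy‑3‑(2‑methoxy‑2‑oxoethyl)‑6‑methylbicyclo[4.3.1]decane‑2‑carboxylate | COC(=O)[C@H]2[C@@H](CC(=O)OC)CC[C@@]3(C)C[C@]2(O)CC[C@@H]3O | intermediate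
11 | methyl (1R,2S,3R,6S,7S)‑3‑(carboxymethyl)‑1,7‑dihydroxy‑6‑methylbicyclo[4.3.1]decane‑2‑carboxylate, lactonised between the carboxymethyl group and the C1 hydroxyl (bridged δ‑lactone) | COC(=O)[C@H]2[C@@H]1CC[C@@]3(C)C[C@]2(OC(=O)C1)CC[C@@H]3O | intermediate
12 | cyclic hemiacetal (both anomers) between the aldehyde and the C1 hydroxyl of methyl (1R,2S,3R,6S,7S)‑1,7‑dihydroxy‑6‑methyl‑3‑(2‑oxoethyl)bicyclo[4.3.1]decane‑2‑carboxylate | COC(=O)[C@H]2[C@@H]1CC[C@@]3(C)C[C@]2(OC(O)C1)CC[C@@H]3O | intermediate
13 | 2‑methylbut‑3‑en‑2‑ol | CC(C)(O)C=C | starting material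
14 | crotonaldehyde, (E)‑but‑2‑enal | C/C=C/C=O | starting material
15 | (2E)‑4‑hydroxy‑4‑methylpent‑2‑enal | CC(C)(O)/C=C/C=O | intermediate
16 | methyl (1R,2S,3S,6S,7S)‑1,7‑dihydroxy‑3‑[(2E,4E)‑6‑hydroxy‑6‑methyl‑1‑oxohepta‑2,4‑dien‑2‑yl]‑6‑methylbicyclo[4.3.1]decane‑2‑carboxylate | COC(=O)[C@H]2[C@@H](/C(C=O)=C\C=C\C(C)(C)O)CC[C@@]3(C)C[C@]2(O)CC[C@@H]3O | intermediate
17 | methyl (1R,2S,3S,6S,7S)‑3‑[(2E,4E)‑1,6‑dihydroxy‑6‑methylhepta‑2,4‑dien‑2‑yl]‑1,7‑dihydroxy‑6‑methylbicyclo[4.3.1]decane‑2‑carboxylate | COC(=O)[C@H]2[C@@H](/C(CO)=C\C=C\C(C)(C)O)CC[C@@]3(C)C[C@]2(O)CC[C@@H]3O | intermediate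
18 | methyl (1R,2R,3S,6S,7S)‑3‑[(2E,4E)‑1,6‑dihydroxy‑6‑methylhepta‑2,4‑dien‑2‑yl]‑1,7‑dihydroxy‑6‑methylbicyclo[4.3.1]decane‑2‑carboxylate | COC(=O)[C@@H]2[C@@H](/C(CO)=C\C=C\C(C)(C)O)CC[C@@]3(C)C[C@]2(O)CC[C@@H]3O | intermediate
19 | CNP0116574.1, (4E,4aS,7S,9R,9aR,12S)‑9,12‑dihydroxy‑4‑[(2E)‑4‑hydroxy‑4‑methylpent‑2‑en‑1‑ylidene]‑7‑methyl‑perhydro‑7,9‑propanocyclohepta[c]pyran‑1‑one (trans‑fused lactone) | CC(C)(O)/C=C/C=C1/COC(=O)[C@@H]2[C@@H]1CC[C@@]1(C)C[C@]2(O)CC[C@@H]1O | target

**Step count:** 10 steps in total; longest linear sequence 9 steps (steps 1–6 and 8–10 from geranylacetone).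

**The three steps most likely to fail**

Step 5. The ketone aldol is uphill and the tricycle needs ring B in a boat, so the cascade may stall, or the ketone enolate may acylate an ester instead. The fallback sets out from 6 and forms the C9–C9a bond first, intermolecularly. A TiCl4‑promoted Mukaiyama aldol addition of 1‑methoxy‑1‑(trimethylsilyloxy)ethene to the ketone (equatorial attack, anti to the axial methyl group) gives methyl (2E)‑5‑[(1S,2S,5R)‑2,5‑dihydroxy‑5‑(2‑methoxy‑2‑oxoethyl)‑1‑methylcyclohexyl]pent‑2‑enoate F1. KN(SiMe3)2 then closes ring B by intramolecular Michael addition of the ester enolate to the enoate, and the bridgehead alkoxide lactonises onto the new CH2CO2Me arm, which brings the route back to 11.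

Step 6. The methyl ester at C9a may be reduced along with the lactone. The fallback sets out from 11 and removes the ester problem before the hydride step. SN2 demethylation with LiI in pyridine at reflux gives the bridged lactone acid F2, which i‑Bu2AlH reduces to the lactol acid F3 (the carboxylate is inert). The same pyrrolidine/PhCO2H condensation with 15 gives the dienal acid F4, and Me3SiCHN2 re‑forms the methyl ester, which brings the route back to 16.

Step 9. Methoxide may trigger retro‑aldol opening of ring B, or the open‑ester equilibrium at C9a may not favour the 9aR epimer strongly enough. The fallback sets out from 16 and moves the epimerisation to the lactone stage, where no alkoxide is needed. Luche reduction is stopped at 17, which is isolated and lactonised with 2‑hydroxypyridine in toluene to the cis‑fused lactone, the C9a epimer of the target F5. DBU in toluene at 60 °C then equilibrates C9a through the lactone enolate, and the route comes back at 19. Whether the trans‑fused lactone is the favoured epimer at this stage is itself uncertain, because allylic strain from the alkylidene works against it.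

**Further compounds**
F1 | step 5 | methyl (2E)‑5‑[(1S,2S,5R)‑2,5‑dihydroxy‑5‑(2‑methoxy‑2‑oxoethyl)‑1‑methylcyclohexyl]pent‑2‑enoate | COC(=O)/C=C/CC[C@@]3(C)C[C@](CC(=O)OC)(O)CC[C@@H]3O
F2 | step 6 | (1R,2S,3R,6S,7S)‑3‑(carboxymethyl)‑1,7‑dihydroxy‑6‑methylbicyclo[4.3.1]decane‑2‑carboxylic acid, lactonised between the carboxymethyl group and the C1 hydroxyl | OC(=O)[C@H]2[C@@H]1CC[C@@]3(C)C[C@]2(OC(=O)C1)CC[C@@H]3O
F3 | step 6 | cyclic hemiacetal between the aldehyde and the C1 hydroxyl of (1R,2S,3R,6S,7S)‑1,7‑dihydroxy‑6‑methyl‑3‑(2‑oxoethyl)bicyclo[4.3.1]decane‑2‑carboxylic acid | OC(=O)[C@H]2[C@@H]1CC[C@@]3(C)C[C@]2(OC(O)C1)CC[C@@H]3O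
F4 | step 6 | (1R,2S,3S,6S,7S)‑1,7‑dihydroxy‑3‑[(2E,4E)‑6‑hydroxy‑6‑methyl‑1‑oxohepta‑2,4‑dien‑2‑yl]‑6‑methylbicyclo[4.3.1]decane‑2‑carboxylic acid | OC(=O)[C@H]2[C@@H](/C(C=O)=C\C=C\C(C)(C)O)CC[C@@]3(C)C[C@]2(O)CC[C@@H]3O
F5 | step 9 | (4E,4aS,7S,9R,9aS,12S)‑9,12‑dihydroxy‑4‑[(2E)‑4‑hydroxy‑4‑methylpent‑2‑en‑1‑ylidene]‑7‑methyl‑perhydro‑7,9‑propanocyclohepta[c]pyran‑1‑one (cis‑fused lactone, C9a epimer of the target) | CC(C)(O)/C=C/C=C1/COC(=O)[C@H]2[C@@H]1CC[C@@]1(C)C[C@]2(O)CC[C@@H]1O
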